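## Structural features

The target (38) is a 28-membered macrolactone; its carbons are numbered here from the lactone carbonyl C1 around the ring to C27, which carries the ring oxygen, and C28 is the methyl group on C27. An all-E pentaene spans C16–C25; it is not conjugated to the C1 carbonyl but is insulated at both ends by sp3 stereocentres (the C15 carbinol and the methyl-bearing C26), and its central C20=C21 bond is flanked by two identical (E,E)-buta-1,3-dienyl arms, C16–C19 and C22–C25. C1–C15 carry the polyol: a syn α-ethyl-β-hydroxy ester (C2, C3), an anti 1,3-diol (C3, C5), a trimethylene gap (C6–C8) between the C5 and C9 carbinols, which are related by a local twofold axis through C7, then a syn (C9, C11) and an anti (C11, C13) 1,3-diol and the C13–C15 triad (13,14-anti, 14,15-syn). C26 and C27 form a syn methyl/acyloxy pair. Fragile points are the pentaene (light, oxygen, acid: C15 is a pentaenylic carbinol), the β-hydroxy ester (retro-aldol, elimination) and the free C5 hydroxyl, which can attack C1 to form a δ-lactone. The real difficulty is to close a 28-membered ring and bring in the labile pentaene without carrying it through the synthesis; the second difficulty is the remote C5/C9 relationship, which no 1,3-induction can reach. The key step exploits the first feature: the C20=C21 unit with its twin dienyl arms is a place where a two-carbon linchpin can be stitched between two alkenyl halide termini, closing the ring and completing the pentaene at once.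

## Logic of the disconnections

38 is cut at the two C(sp2)–C(sp2) single bonds C19–C20 and C21–C22, which gives 36 and 18. In one sentence: a three-component double Stille stitching of the open-chain iodide/bromide ester 36 with the two-carbon linchpin 18 closes the ring and creates the pentaene in the last step. The cut removes the macrocycle and the pentaene together and leaves an acyclic ester with two stable dienyl halides. The forward step must give two stereoretentive couplings, the second of them intramolecular in preference to oligomerisation; the iodide/bromide difference in 36 fixes their order.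

36 is cut at C12–C13 (aldol), after adding back the protecting groups and returning C11 to the ketone level, which gives 22 and 30. This splits the chain near its middle. The forward step must set C13 by 1,5-induction from the C9 ether of 22 against the weaker Felkin bias of 30; C11 then follows by hydroxyl-directed 1,3-anti reduction.

22 is cut at the ester bond C1–O(C27), which gives 13 and 20. The bond that is usually kept for a macrolactonisation is made here intermolecularly between two small pieces. The forward step must acylate a hindered secondary alcohol with an α-branched acid without epimerising C2.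

13 is cut at C2–C3 (auxiliary-controlled syn aldol), which gives 7 and 8. C2 and C3 are set together and independently of C5. The forward step must react at the aldehyde of 7 and leave its methyl ketone untouched.

7 is traced through 5 and 4 to 3, and 3 is cut at C4–C5 and C9–C10, which gives 1 and two allyl units. Because C5 and C9 have the same configuration about a local twofold axis, both are set by one catalyst in a two-directional operation on a commodity diol. The price is that the two homotopic allyl termini of 4 must be told apart, which is done by mono-oxidation to 5 (methyl ketone for the later aldol) followed by cleavage of the other alkene to the aldehyde of 7.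

20 is cut at C22–C23 (Stille coupling with the same linchpin 18, via 19), which gives 17. 17 is traced through 15 to 14 by cutting C25–C26 (acetylide opening of the epoxide). Both stereocentres are bought with 14, one being inverted. The forward steps need anti opening, E-selective hydrometalation and mono-coupling of 18.

30 is traced through 29 and 28 to 27, which is cut at C14–C15 (auxiliary-controlled syn aldol) into 24 and 25; 24 comes from 23 in one step. The bromodiene arm is thus present from the first C–C bond formation of this fragment. The forward step needs clean 1,2-addition to the dienal and retention of its E,E geometry.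

## Other disconnections considered

Alternative 1: Cut the lactone C1–O bond; the forward key step is a Yamaguchi macrolactonisation of the seco acid A1 (free C27 hydroxyl, the six other hydroxyls as TBS ethers), followed by desilylation to 38. This is the first plan that comes to mind. A1 already contains the pentaene, which would have to survive the last assembly steps, the activation with base and heat, and a global deprotection. The C27 hydroxyl is secondary with a branch at C26 and the acid is α-branched, so closure is slow and oligomerisation competes. Extra steps are also needed to unmask C1 and C27 selectively. The chosen plan makes the same ester bond intermolecularly on small fragments.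

Alternative 2: Cut the C20=C21 double bond; the forward key step is an intramolecular Horner–Wadsworth–Emmons olefination of the phosphonate–dienal A2. Because the pentaene of 38 is not conjugated to a carbonyl, the phosphonate in A2 is an unstabilised dienylic one. Its anion needs a strong base, which threatens the β-silyloxy ester by elimination, and it offers little E/Z control at the new double bond; pentaene geometric isomers are very hard to separate. The stitching is stereospecific and neutral.

Alternative 3: Cut C15–C16; the forward key step is a Nozaki–Hiyama–Kishi macrocyclisation of the pentaenyl iodide–aldehyde A3, which closes the ring and creates the C15 carbinol. C15 would be set only by the Felkin bias of the C14 methyl group, so a mixture is expected at the last C–C bond. A labile pentaenyl iodide and an epimerisable α-methyl aldehyde must also coexist in one molecule. The chosen plan sets C15 with an auxiliary on a small intermediate and forms no stereocentre at ring closure.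

Key step: step 23

Remark (assumption): in step 1 the (R)-configured ligand is taken to deliver the (4S,8S)-diol; if the sense of induction is the opposite, the (S)-ligand is used and nothing else changes.
Abbreviations: PMB = 4-methoxybenzyl, TBS = tert-butyldimethylsilyl. Compounds 1, 8, 14, 18, 23 and 25 are taken as catalogue compounds.

## Steps

Step 1
Reactants: 1 pentane-1,5-diol
Product: 3 (4S,8S)-undeca-1,10-diene-4,8-diol, via mono-allylated diol 2 (not isolated)
Conditions: allyl acetate (10 equiv), [Ir(cod)Cl]2 (5 mol%), (R)-Cl,MeO-BIPHEP (10 mol%), 4-chloro-3-nitrobenzoic acid (20 mol%), Cs2CO3 (40 mol%), 1,4-dioxane, 90 °C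
Reagents that add atoms: allyl acetate, CC(=O)OCC=C
Why: Two-fold iridium-catalysed transfer-hydrogenative carbonyl allylation from the alcohol oxidation level (Krische allylation): each primary alcohol is dehydrogenated to the aldehyde and trapped by the chiral π-allyliridium C,O-benzoate complex, so the labile dialdehyde is never handled. C5 and C9 are both set by the catalyst; two independent enantioselective events should raise the enantiopurity of the C2-symmetric diol (Horeau amplification), and the minor meso isomer is removed by chromatography.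

Step 2
Reactants: 3 (4S,8S)-undeca-1,10-diene-4,8-diol
Product: 4 (4S,8S)-4,8-bis[(4-methoxybenzyl)oxy]undeca-1,10-diene
Conditions: NaH, 4-methoxybenzyl chloride, Bu4NI (cat.), DMF, 0 °C to rt
Reagents that add atoms: 4-methoxybenzyl chloride, COc1ccc(CCl)cc1
Why: Williamson etherification of both secondary alkoxides; the PMB ether at C9 is needed later as the directing group of the 1,5-anti aldol.

Step 3
Reactants: 4 (4S,8S)-4,8-bis[(4-methoxybenzyl)oxy]undeca-1,10-diene
Product: 5 (4S,8S)-4,8-bis[(4-methoxybenzyl)oxy]undec-10-en-2-one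
Conditions: PdCl2 (10 mol%), CuCl (1 equiv), O2 (1 atm), DMF/H2O (7:1), rt, stopped near half conversion; unreacted 4 recycled
Reagents that add atoms: water, O
Why: Tsuji–Wacker oxidation (Markovnikov hydroxypalladation, β-hydride elimination) turns one allyl group into the methyl ketone. The two termini of 4 are homotopic, so mono-oxidation gives a single compound; the step is statistical and is run to partial conversion with recovery of 4 and chromatographic removal of the diketone.

Step 4
Reactants: 5 (4S,8S)-4,8-bis[(4-methoxybenzyl)oxy]undec-10-en-2-one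
Product: 7 (3S,7S)-3,7-bis[(4-methoxybenzyl)oxy]-9-oxodecanal, via vicinal diol 6 (not isolated)
Conditions: OsO4 (2 mol%), NaIO4 (4 equiv), 2,6-lutidine, 1,4-dioxane/H2O (3:1), rt
Reagents that add atoms: osmium tetroxide (catalytic oxygen-transfer agent), O=[Os](=O)(=O)=O; sodium periodate (stoichiometric oxygen source), [Na+].[O-]I(=O)(=O)=O
Why: Lemieux–Johnson oxidation: osmylation of the only remaining alkene and periodate cleavage of the diol give the C3 aldehyde with loss of one carbon; the ketone and the PMB ethers are inert and 2,6-lutidine suppresses over-oxidation.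

Step 5
Reactants: 7 (3S,7S)-3,7-bis[(4-methoxybenzyl)oxy]-9-oxodecanal, 8 (4S)-4-benzyl-3-butanoyl-1,3-oxazolidin-2-one
Product: 10 (4S)-4-benzyl-3-[(2S,3R,5S,9S)-2-ethyl-3-hydroxy-5,9-bis[(4-methoxybenzyl)oxy]-11-oxododecanoyl]-1,3-oxazolidin-2-one, via Z-dibutylboron enolate 9 (not isolated)
Conditions: 8 (1.5 equiv), Bu2BOTf (1.4 equiv), i-Pr2NEt, CH2Cl2, −78 to 0 °C; then 7, −78 to 0 °C; pH 7 buffer, MeOH, 30% H2O2, 0 °C
Reagents that add atoms: none
Why: Evans syn aldol through the Z-boron enolate and a Zimmerman–Traxler chair; the (S)-benzyl auxiliary fixes the enolate face and sets C2 (S) and C3 (R) regardless of the remote C5 centre. The aldehyde reacts far faster than the methyl ketone, and no free Bu2BOTf is left over to enolise the ketone.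

Step 6
Reactants: 10 (4S)-4-benzyl-3-[(2S,3R,5S,9S)-2-ethyl-3-hydroxy-5,9-bis[(4-methoxybenzyl)oxy]-11-oxododecanoyl]-1,3-oxazolidin-2-one
Product: 11 (4S)-4-benzyl-3-[(2S,3R,5S,9S)-3-[(tert-butyldimethylsilyl)oxy]-2-ethyl-5,9-bis[(4-methoxybenzyl)oxy]-11-oxododecanoyl]-1,3-oxazolidin-2-one
Conditions: TBSOTf, 2,6-lutidine, CH2Cl2, −78 °C
Reagents that add atoms: tert-butyldimethylsilyl triflate, CC(C)(C)[Si](C)(C)OS(=O)(=O)C(F)(F)F
Why: Silylation of the C3 hydroxyl blocks retro-aldol and elimination in the later base-mediated steps; at −78 °C with a pyridine base the methyl ketone is not converted into a silyl enol ether.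

Step 7
Reactants: 11 (4S)-4-benzyl-3-[(2S,3R,5S,9S)-3-[(tert-butyldimethylsilyl)oxy]-2-ethyl-5,9-bis[(4-methoxybenzyl)oxy]-11-oxododecanoyl]-1,3-oxazolidin-2-one
Product: 13 (2S,3R,5S,9S)-3-[(tert-butyldimethylsilyl)oxy]-2-ethyl-5,9-bis[(4-methoxybenzyl)oxy]-11-oxododecanoic acid, via peroxy acid 12 (not isolated)
Conditions: LiOH, 30% H2O2, THF/H2O (3:1), 0 °C; then aq. Na2SO3; 1 M HCl to pH 3
Reagents that add atoms: hydrogen peroxide, OO
Why: Lithium hydroperoxide attacks the exocyclic imide carbonyl selectively and is a weak base, so the auxiliary is released without epimerisation at C2 or β-elimination next to the ketone; sulfite reduces the peroxy acid to the acid.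

Step 8
Reactants: 14 (2R,3R)-2,3-dimethyloxirane
Product: 15 (2R,3R)-3-methylpent-4-yn-2-ol
Conditions: lithium acetylide–ethylenediamine complex (1.5 equiv), DMSO, 15 °C to rt; aq. NH4Cl
Reagents that add atoms: lithium acetylide–ethylenediamine complex, [Li+].[C-]#C.NCCN
Why: SN2 opening of the C2-symmetric trans-epoxide by acetylide: inversion at the attacked carbon (C26) and retention at C27 give the syn methyl/hydroxyl pair, and attack at either epoxide carbon gives the same product.

Step 9
Reactants: 15 (2R,3R)-3-methylpent-4-yn-2-ol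
Product: 17 (2R,3R,4E)-5-iodo-3-methylpent-4-en-2-ol, via alkenylzirconocene 16 (not isolated)
Conditions: Cp2Zr(H)Cl (2.3 equiv), THF, rt, dark; then I2 (1.1 equiv), 0 °C
Reagents that add atoms: iodine, II
Why: Hydrozirconation: the first equivalent is consumed by the hydroxyl, the second adds Zr–H syn across the alkyne with zirconium at the terminal carbon, and iodinolysis with retention gives the E-alkenyl iodide.

Step 10
Reactants: 17 (2R,3R,4E)-5-iodo-3-methylpent-4-en-2-ol, 18 (E)-1,2-bis(tributylstannyl)ethene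
Product: 19 (2R,3R,4E,6E)-3-methyl-7-(tributylstannyl)hepta-4,6-dien-2-ol
Conditions: 18 (3 equiv), PdCl2(MeCN)2 (5 mol%), DMF, rt, dark; excess 18 recovered
Reagents that add atoms: none
Why: Stille coupling with retention at both sp2 carbons; the excess of the distannane ensures that only one tin terminus reacts, and the free hydroxyl is tolerated.

Step 11
Reactants: 19 (2R,3R,4E,6E)-3-methyl-7-(tributylstannyl)hepta-4,6-dien-2-ol
Product: 20 (2R,3R,4E,6E)-7-iodo-3-methylhepta-4,6-dien-2-ol
Conditions: I2 (1.05 equiv), CH2Cl2, 0 °C, dark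
Reagents that add atoms: iodine, II
Why: Iododestannylation is an ipso substitution with retention of the alkene geometry and is much faster than addition of iodine to the diene.

Step 12
Reactants: 13 (2S,3R,5S,9S)-3-[(tert-butyldimethylsilyl)oxy]-2-ethyl-5,9-bis[(4-methoxybenzyl)oxy]-11-oxododecanoic acid, 20 (2R,3R,4E,6E)-7-iodo-3-methylhepta-4,6-dien-2-ol
Product: 22 (2R,3R,4E,6E)-7-iodo-3-methylhepta-4,6-dien-2-yl (2S,3R,5S,9S)-3-[(tert-butyldimethylsilyl)oxy]-2-ethyl-5,9-bis[(4-methoxybenzyl)oxy]-11-oxododecanoate, via mixed anhydride 21 (not isolated)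
Conditions: 2,4,6-trichlorobenzoyl chloride, Et3N, THF, rt; then 20, DMAP, toluene, rt
Reagents that add atoms: none
Why: Yamaguchi esterification: DMAP attacks the less hindered carbonyl of the mixed anhydride and transfers the acyl group to the secondary alcohol; the step is intermolecular, so no dilution is needed, and the β-silyloxy acid is not prone to epimerisation under these conditions.

Step 13
Reactants: 23 potassium (1E,3E)-5-oxopenta-1,3-dien-1-olate (glutaconaldehyde potassium salt)
Product: 24 (2E,4E)-5-bromopenta-2,4-dienal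
Conditions: PPh3, Br2, CH2Cl2, 0 °C; then 23, 0 °C to rt; I2 (cat.), rt
Reagents that add atoms: bromine, BrBr
Why: The enolate oxygen is activated as an oxyphosphonium ion and replaced by bromide in a vinylogous addition–elimination; the 2E,4E isomer is the thermodynamic one and is reached by iodine-catalysed equilibration.

Step 14
Reactants: 24 (2E,4E)-5-bromopenta-2,4-dienal, 25 (4S)-4-benzyl-3-propanoyl-1,3-oxazolidin-2-one
Product: 27 (4S)-4-benzyl-3-[(2S,3R,4E,6E)-7-bromo-3-hydroxy-2-methylhepta-4,6-dienoyl]-1,3-oxazolidin-2-one, via Z-dibutylboron enolate 26 (not isolated)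
Conditions: 25, Bu2BOTf, i-Pr2NEt, CH2Cl2, 0 °C; then 24, −78 to 0 °C; pH 7 buffer, MeOH, 30% H2O2, 0 °C
Reagents that add atoms: none
Why: Evans syn aldol (Z-boron enolate, Zimmerman–Traxler chair); the auxiliary sets the future C14 and C15 together, and the closed transition state gives 1,2-addition to the dienal with its geometry untouched.

Step 15
Reactants: 27 (4S)-4-benzyl-3-[(2S,3R,4E,6E)-7-bromo-3-hydroxy-2-methylhepta-4,6-dienoyl]-1,3-oxazolidin-2-one
Product: 28 (2S,3R,4E,6E)-7-bromo-3-hydroxy-N-methoxy-N,2-dimethylhepta-4,6-dienamide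
Conditions: MeNH(OMe)·HCl, AlMe3, THF, −20 to 0 °C; aq. potassium sodium tartrate
Reagents that add atoms: N,O-dimethylhydroxylamine hydrochloride, CNOC.Cl
Why: Weinreb transamidation with the aluminium amide, assisted by the free β-hydroxyl, which directs attack to the exocyclic carbonyl; no enolisable position is exposed to base.

Step 16
Reactants: 28 (2S,3R,4E,6E)-7-bromo-3-hydroxy-N-methoxy-N,2-dimethylhepta-4,6-dienamide
Product: 29 (2S,3R,4E,6E)-7-bromo-3-[(tert-butyldimethylsilyl)oxy]-N-methoxy-N,2-dimethylhepta-4,6-dienamide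
Conditions: TBSOTf, 2,6-lutidine, CH2Cl2, −78 °C
Reagents that add atoms: tert-butyldimethylsilyl triflate, CC(C)(C)[Si](C)(C)OS(=O)(=O)C(F)(F)F
Why: Silylation of the dienylic C15 hydroxyl under non-ionising conditions; a silyl ether is chosen because it does not chelate and survives the later oxidative and acidic steps.

Step 17
Reactants: 29 (2S,3R,4E,6E)-7-bromo-3-[(tert-butyldimethylsilyl)oxy]-N-methoxy-N,2-dimethylhepta-4,6-dienamide
Product: 30 (2S,3R,4E,6E)-7-bromo-3-[(tert-butyldimethylsilyl)oxy]-2-methylhepta-4,6-dienal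
Conditions: i-Bu2AlH, THF, −78 °C; aq. potassium sodium tartrate; used at once
Reagents that add atoms: none
Why: Reduction of the Weinreb amide stops at the chelated tetrahedral intermediate, which gives the aldehyde only on work-up; at −78 °C the α-stereocentre is not epimerised.

Step 18
Reactants: 22 (2R,3R,4E,6E)-7-iodo-3-methylhepta-4,6-dien-2-yl (2S,3R,5S,9S)-3-[(tert-butyldimethylsilyl)oxy]-2-ethyl-5,9-bis[(4-methoxybenzyl)oxy]-11-oxododecanoate, 30 (2S,3R,4E,6E)-7-bromo-3-[(tert-butyldimethylsilyl)oxy]-2-methylhepta-4,6-dienal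
Product: 32 (2R,3R,4E,6E)-7-iodo-3-methylhepta-4,6-dien-2-yl (2S,3R,5S,9S,13R,14R,15R,16E,18E)-19-bromo-3,15-bis[(tert-butyldimethylsilyl)oxy]-2-ethyl-13-hydroxy-5,9-bis[(4-methoxybenzyl)oxy]-14-methyl-11-oxononadeca-16,18-dienoate, via dicyclohexylboron enolate 31 (not isolated)
Conditions: (c-C6H11)2BCl, Et3N, Et2O, −78 to 0 °C; then 30, −78 to −20 °C; pH 7 buffer, MeOH, 30% H2O2, 0 °C
Reagents that add atoms: none
Why: 1,5-anti boron aldol: the terminal boron enolate of the β-PMB-oxy methyl ketone adds through a boat-like transition state in which the C9 ether oxygen contacts the formyl hydrogen, which sets C13 anti to C9. The α-methyl group of 30 has a weaker, opposing Felkin preference that the enolate bias is expected to override; the ester, silyl ethers and both halodienes are inert.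

Step 19
Reactants: 32 (2R,3R,4E,6E)-7-iodo-3-methylhepta-4,6-dien-2-yl (2S,3R,5S,9S,13R,14R,15R,16E,18E)-19-bromo-3,15-bis[(tert-butyldimethylsilyl)oxy]-2-ethyl-13-hydroxy-5,9-bis[(4-methoxybenzyl)oxy]-14-methyl-11-oxononadeca-16,18-dienoate
Product: 33 (2R,3R,4E,6E)-7-iodo-3-methylhepta-4,6-dien-2-yl (2S,3R,5S,9S,11R,13R,14R,15R,16E,18E)-19-bromo-3,15-bis[(tert-butyldimethylsilyl)oxy]-2-ethyl-11,13-dihydroxy-5,9-bis[(4-methoxybenzyl)oxy]-14-methylnonadeca-16,18-dienoate
Conditions: Me4NBH(OAc)3, MeCN/AcOH (1:1), −30 to −20 °C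
Reagents that add atoms: none
Why: Evans–Saksena reduction: ligand exchange at the C13 hydroxyl gives an alkoxy(diacetoxy)borohydride that delivers hydride intramolecularly to the acid-activated C11 ketone through a chair, which sets C11 anti to C13 and therefore syn to C9 (the descriptor 11R reflects the PMB ether at C9; the geometry is that of 11S in 38).

Step 20
Reactants: 33 (2R,3R,4E,6E)-7-iodo-3-methylhepta-4,6-dien-2-yl (2S,3R,5S,9S,11R,13R,14R,15R,16E,18E)-19-bromo-3,15-bis[(tert-butyldimethylsilyl)oxy]-2-ethyl-11,13-dihydroxy-5,9-bis[(4-methoxybenzyl)oxy]-14-methylnonadeca-16,18-dienoate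
Product: 34 (2R,3R,4E,6E)-7-iodo-3-methylhepta-4,6-dien-2-yl (2S,3R,5S,9S,11S,13R,14R,15R,16E,18E)-19-bromo-3,11,13,15-tetrakis[(tert-butyldimethylsilyl)oxy]-2-ethyl-5,9-bis[(4-methoxybenzyl)oxy]-14-methylnonadeca-16,18-dienoate
Conditions: TBSOTf (3 equiv), 2,6-lutidine, CH2Cl2, −78 to 0 °C
Reagents that add atoms: tert-butyldimethylsilyl triflate, CC(C)(C)[Si](C)(C)OS(=O)(=O)C(F)(F)F
Why: Silylation of both new hydroxyls removes the free C11 hydroxyl next to the C9 PMB ether, which would otherwise trap the oxocarbenium ion of the next step as a cyclic acetal.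

Step 21
Reactants: 34 (2R,3R,4E,6E)-7-iodo-3-methylhepta-4,6-dien-2-yl (2S,3R,5S,9S,11S,13R,14R,15R,16E,18E)-19-bromo-3,11,13,15-tetrakis[(tert-butyldimethylsilyl)oxy]-2-ethyl-5,9-bis[(4-methoxybenzyl)oxy]-14-methylnonadeca-16,18-dienoate
Product: 35 (2R,3R,4E,6E)-7-iodo-3-methylhepta-4,6-dien-2-yl (2S,3R,5S,9S,11S,13R,14R,15R,16E,18E)-19-bromo-3,11,13,15-tetrakis[(tert-butyldimethylsilyl)oxy]-2-ethyl-5,9-dihydroxy-14-methylnonadeca-16,18-dienoate
Conditions: DDQ (2.5 equiv), CH2Cl2/pH 7 phosphate buffer (10:1), 0 °C, dark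
Reagents that add atoms: none
Why: Oxidative PMB cleavage: hydride abstraction from the electron-rich anisyl methylene gives an oxocarbenium ion that water hydrolyses. The halodienes are electron-poorer than the anisyl groups and the C15 oxygen is silylated, so oxidation or cycloaddition at the dienes should be slower than debenzylation.

Step 22
Reactants: 35 (2R,3R,4E,6E)-7-iodo-3-methylhepta-4,6-dien-2-yl (2S,3R,5S,9S,11S,13R,14R,15R,16E,18E)-19-bromo-3,11,13,15-tetrakis[(tert-butyldimethylsilyl)oxy]-2-ethyl-5,9-dihydroxy-14-methylnonadeca-16,18-dienoate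
Product: 36 (2R,3R,4E,6E)-7-iodo-3-methylhepta-4,6-dien-2-yl (2S,3R,5S,9S,11S,13R,14R,15R,16E,18E)-19-bromo-2-ethyl-3,5,9,11,13,15-hexahydroxy-14-methylnonadeca-16,18-dienoate
Conditions: HF·pyridine, pyridine, THF, 0 °C to rt, dark
Reagents that add atoms: none
Why: Fluoride-driven cleavage of the four secondary silyl ethers under pyridine-buffered conditions; all protecting groups are removed while C15 is flanked only by a bromodiene, which ionises far less readily than the pentaenylic carbinol of 38 would.

Step 23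
Reactants: 36 (2R,3R,4E,6E)-7-iodo-3-methylhepta-4,6-dien-2-yl (2S,3R,5S,9S,11S,13R,14R,15R,16E,18E)-19-bromo-2-ethyl-3,5,9,11,13,15-hexahydroxy-14-methylnonadeca-16,18-dienoate, 18 (E)-1,2-bis(tributylstannyl)ethene
Product: 38 (3S,4R,6S,10S,12S,14R,15R,16R,17E,19E,21E,23E,25E,27R,28R)-3-ethyl-4,6,10,12,14,16-hexahydroxy-15,27,28-trimethyl-1-oxacyclooctacosa-17,19,21,23,25-pentaen-2-one, via trienylstannane 37 (not isolated)
Conditions: 18 (1.2 equiv), Pd2(dba)3·CHCl3 (10 mol%), AsPh3 (40 mol%), DMF/THF (1:1), degassed, dark, slow addition of 36 at 25 °C to about 1 mM, then 40 °C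
Reagents that add atoms: none
Why: Zerovalent palladium inserts first into the more reactive C22–I bond of 36; transmetalation with one tin terminus of 18 and reductive elimination form C21–C22 and leave the trienylstannane 37, whose remaining C20–Sn bond couples intramolecularly with the C19–Br terminus after a second oxidative addition, forming C19–C20 and closing the ring. The closest known reaction type is the double Stille stitching of an open-chain bis(alkenyl iodide) with (E)-1,2-bis(tributylstannyl)ethene to a conjugated triene macrocycle; here the same linchpin is set between two dienyl halides so that a pentaene results. The 28-membered ring is closed end to end by reductive elimination from a large palladacycle carrying the C19 and C20 alkenyl groups cis on palladium; no small-ring stereoelectronic constraint applies and the cost is entropic only. No stereocentre is formed: all ten are already in 36, and the five alkene geometries follow from the E geometry of 18 and of the two dienyl halides, because oxidative addition, transmetalation and reductive elimination all proceed with retention at sp2 carbon. The step needs ring closure to win over oligomerisation and the first coupling to occur at one end only: the iodide/bromide difference fixes the order of events, slow addition of 36 to an excess of 18 caps each iodide with a linchpin before it can meet a stannane-bearing chain, and high dilution favours the intramolecular second coupling. The conditions are neutral, so the six free hydroxyls and the β-hydroxy ester should be tolerated, and the pentaene is formed last and meets no further reagent.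

## Compound list

1 | pentane-1,5-diol | OCCCCCO | starting material
2 | (5S)-oct-7-ene-1,5-diol (mono-allylated diol) | OCCCC[C@H](O)CC=C | intermediate (not isolated)
3 | (4S,8S)-undeca-1,10-diene-4,8-diol | C=CC[C@@H](O)CCC[C@H](O)CC=C | intermediate
4 | (4S,8S)-4,8-bis[(4-methoxybenzyl)oxy]undeca-1,10-diene | C=CC[C@@H](OCc1ccc(OC)cc1)CCC[C@H](OCc1ccc(OC)cc1)CC=C | intermediate
5 | (4S,8S)-4,8-bis[(4-methoxybenzyl)oxy]undec-10-en-2-one | C=CC[C@@H](OCc1ccc(OC)cc1)CCC[C@H](OCc1ccc(OC)cc1)CC(C)=O | intermediate
6 | (4S,8S)-10,11-dihydroxy-4,8-bis[(4-methoxybenzyl)oxy]undecan-2-one (both C10 epimers) | OCC(O)C[C@@H](OCc1ccc(OC)cc1)CCC[C@H](OCc1ccc(OC)cc1)CC(C)=O | intermediate (not isolated)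
7 | (3S,7S)-3,7-bis[(4-methoxybenzyl)oxy]-9-oxodecanal | O=CC[C@@H](OCc1ccc(OC)cc1)CCC[C@H](OCc1ccc(OC)cc1)CC(C)=O | intermediate
8 | (4S)-4-benzyl-3-butanoyl-1,3-oxazolidin-2-one | CCCC(=O)N1[C@@H](Cc2ccccc2)COC1=O | starting material
9 | Z-dibutylboron enolate of 8 | CC/C=C(\OB(CCCC)CCCC)N1[C@@H](Cc2ccccc2)COC1=O | intermediate (not isolated)
10 | (4S)-4-benzyl-3-[(2S,3R,5S,9S)-2-ethyl-3-hydroxy-5,9-bis[(4-methoxybenzyl)oxy]-11-oxododecanoyl]-1,3-oxazolidin-2-one | O=C([C@@H](CC)[C@H](O)C[C@@H](OCc1ccc(OC)cc1)CCC[C@H](OCc1ccc(OC)cc1)CC(C)=O)N1[C@@H](Cc2ccccc2)COC1=O | intermediate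
11 | C3 TBS ether of 10 | O=C([C@@H](CC)[C@H](O[Si](C)(C)C(C)(C)C)C[C@@H](OCc1ccc(OC)cc1)CCC[C@H](OCc1ccc(OC)cc1)CC(C)=O)N1[C@@H](Cc2ccccc2)COC1=O | intermediate
12 | (2S,3R,5S,9S)-3-[(tert-butyldimethylsilyl)oxy]-2-ethyl-5,9-bis[(4-methoxybenzyl)oxy]-11-oxododecaneperoxoic acid | OOC(=O)[C@@H](CC)[C@H](O[Si](C)(C)C(C)(C)C)C[C@@H](OCc1ccc(OC)cc1)CCC[C@H](OCc1ccc(OC)cc1)CC(C)=O | intermediate (not isolated)
13 | (2S,3R,5S,9S)-3-[(tert-butyldimethylsilyl)oxy]-2-ethyl-5,9-bis[(4-methoxybenzyl)oxy]-11-oxododecanoic acid | OC(=O)[C@@H](CC)[C@H](O[Si](C)(C)C(C)(C)C)C[C@@H](OCc1ccc(OC)cc1)CCC[C@H](OCc1ccc(OC)cc1)CC(C)=O | intermediate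
14 | (2R,3R)-2,3-dimethyloxirane | C[C@H]1O[C@@H]1C | starting material
15 | (2R,3R)-3-methylpent-4-yn-2-ol | C#C[C@@H](C)[C@@H](C)O | intermediate
16 | E-alkenylzirconocene chloride from 15 (zirconium at C5; hydroxyl as zirconocene chloride alkoxide) | Cl[Zr](C1C=CC=C1)(C1C=CC=C1)/C=C/[C@@H](C)[C@@H](C)O[Zr](Cl)(C1C=CC=C1)C1C=CC=C1 | intermediate (not isolated)
17 | (2R,3R,4E)-5-iodo-3-methylpent-4-en-2-ol | I/C=C/[C@@H](C)[C@@H](C)O | intermediate
18 | (E)-1,2-bis(tributylstannyl)ethene | CCCC[Sn](CCCC)(CCCC)/C=C/[Sn](CCCC)(CCCC)CCCC | starting material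
19 | (2R,3R,4E,6E)-3-methyl-7-(tributylstannyl)hepta-4,6-dien-2-ol | CCCC[Sn](CCCC)(CCCC)/C=C/C=C/[C@@H](C)[C@@H](C)O | intermediate
20 | (2R,3R,4E,6E)-7-iodo-3-methylhepta-4,6-dien-2-ol | I/C=C/C=C/[C@@H](C)[C@@H](C)O | intermediate
21 | mixed anhydride of 13 with 2,4,6-trichlorobenzoic acid | O=C(OC(=O)c1c(Cl)cc(Cl)cc1Cl)[C@@H](CC)[C@H](O[Si](C)(C)C(C)(C)C)C[C@@H](OCc1ccc(OC)cc1)CCC[C@H](OCc1ccc(OC)cc1)CC(C)=O | intermediate (not isolated)
22 | (2R,3R,4E,6E)-7-iodo-3-methylhepta-4,6-dien-2-yl (2S,3R,5S,9S)-3-[(tert-butyldimethylsilyl)oxy]-2-ethyl-5,9-bis[(4-methoxybenzyl)oxy]-11-oxododecanoate | I/C=C/C=C/[C@@H](C)[C@@H](C)OC(=O)[C@@H](CC)[C@H](O[Si](C)(C)C(C)(C)C)C[C@@H](OCc1ccc(OC)cc1)CCC[C@H](OCc1ccc(OC)cc1)CC(C)=O | intermediate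
23 | potassium (1E,3E)-5-oxopenta-1,3-dien-1-olate | [K+].[O-]/C=C/C=C/C=O | starting material
24 | (2E,4E)-5-bromopenta-2,4-dienal | O=C/C=C/C=C/Br | intermediate
25 | (4S)-4-benzyl-3-propanoyl-1,3-oxazolidin-2-one | CCC(=O)N1[C@@H](Cc2ccccc2)COC1=O | starting material
26 | Z-dibutylboron enolate of 25 | C/C=C(\OB(CCCC)CCCC)N1[C@@H](Cc2ccccc2)COC1=O | intermediate (not isolated)
27 | (4S)-4-benzyl-3-[(2S,3R,4E,6E)-7-bromo-3-hydroxy-2-methylhepta-4,6-dienoyl]-1,3-oxazolidin-2-one | O=C([C@@H](C)[C@H](O)/C=C/C=C/Br)N1[C@@H](Cc2ccccc2)COC1=O | intermediate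
28 | (2S,3R,4E,6E)-7-bromo-3-hydroxy-N-methoxy-N,2-dimethylhepta-4,6-dienamide | CON(C)C(=O)[C@@H](C)[C@H](O)/C=C/C=C/Br | intermediate
29 | (2S,3R,4E,6E)-7-bromo-3-[(tert-butyldimethylsilyl)oxy]-N-methoxy-N,2-dimethylhepta-4,6-dienamide | CON(C)C(=O)[C@@H](C)[C@H](O[Si](C)(C)C(C)(C)C)/C=C/C=C/Br | intermediate
30 | (2S,3R,4E,6E)-7-bromo-3-[(tert-butyldimethylsilyl)oxy]-2-methylhepta-4,6-dienal | O=C[C@@H](C)[C@H](O[Si](C)(C)C(C)(C)C)/C=C/C=C/Br | intermediate
31 | dicyclohexylboron enolate of 22 (terminal enolate C11=C12) | I/C=C/C=C/[C@@H](C)[C@@H](C)OC(=O)[C@@H](CC)[C@H](O[Si](C)(C)C(C)(C)C)C[C@@H](OCc1ccc(OC)cc1)CCC[C@H](OCc1ccc(OC)cc1)CC(=C)OB(C1CCCCC1)C1CCCCC1 | intermediate (not isolated)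
32 | (2R,3R,4E,6E)-7-iodo-3-methylhepta-4,6-dien-2-yl (2S,3R,5S,9S,13R,14R,15R,16E,18E)-19-bromo-3,15-bis[(tert-butyldimethylsilyl)oxy]-2-ethyl-13-hydroxy-5,9-bis[(4-methoxybenzyl)oxy]-14-methyl-11-oxononadeca-16,18-dienoate | I/C=C/C=C/[C@@H](C)[C@@H](C)OC(=O)[C@@H](CC)[C@H](O[Si](C)(C)C(C)(C)C)C[C@@H](OCc1ccc(OC)cc1)CCC[C@H](OCc1ccc(OC)cc1)CC(=O)C[C@@H](O)[C@@H](C)[C@H](O[Si](C)(C)C(C)(C)C)/C=C/C=C/Br | intermediate
33 | (2R,3R,4E,6E)-7-iodo-3-methylhepta-4,6-dien-2-yl (2S,3R,5S,9S,11R,13R,14R,15R,16E,18E)-19-bromo-3,15-bis[(tert-butyldimethylsilyl)oxy]-2-ethyl-11,13-dihydroxy-5,9-bis[(4-methoxybenzyl)oxy]-14-methylnonadeca-16,18-dienoate | I/C=C/C=C/[C@@H](C)[C@@H](C)OC(=O)[C@@H](CC)[C@H](O[Si](C)(C)C(C)(C)C)C[C@@H](OCc1ccc(OC)cc1)CCC[C@H](OCc1ccc(OC)cc1)C[C@H](O)C[C@@H](O)[C@@H](C)[C@H](O[Si](C)(C)C(C)(C)C)/C=C/C=C/Br | intermediate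
34 | (2R,3R,4E,6E)-7-iodo-3-methylhepta-4,6-dien-2-yl (2S,3R,5S,9S,11S,13R,14R,15R,16E,18E)-19-bromo-3,11,13,15-tetrakis[(tert-butyldimethylsilyl)oxy]-2-ethyl-5,9-bis[(4-methoxybenzyl)oxy]-14-methylnonadeca-16,18-dienoate | I/C=C/C=C/[C@@H](C)[C@@H](C)OC(=O)[C@@H](CC)[C@H](O[Si](C)(C)C(C)(C)C)C[C@@H](OCc1ccc(OC)cc1)CCC[C@H](OCc1ccc(OC)cc1)C[C@H](O[Si](C)(C)C(C)(C)C)C[C@@H](O[Si](C)(C)C(C)(C)C)[C@@H](C)[C@H](O[Si](C)(C)C(C)(C)C)/C=C/C=C/Br | intermediate
35 | (2R,3R,4E,6E)-7-iodo-3-methylhepta-4,6-dien-2-yl (2S,3R,5S,9S,11S,13R,14R,15R,16E,18E)-19-bromo-3,11,13,15-tetrakis[(tert-butyldimethylsilyl)oxy]-2-ethyl-5,9-dihydroxy-14-methylnonadeca-16,18-dienoate | I/C=C/C=C/[C@@H](C)[C@@H](C)OC(=O)[C@@H](CC)[C@H](O[Si](C)(C)C(C)(C)C)C[C@@H](O)CCC[C@H](O)C[C@H](O[Si](C)(C)C(C)(C)C)C[C@@H](O[Si](C)(C)C(C)(C)C)[C@@H](C)[C@H](O[Si](C)(C)C(C)(C)C)/C=C/C=C/Br | intermediate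
36 | (2R,3R,4E,6E)-7-iodo-3-methylhepta-4,6-dien-2-yl (2S,3R,5S,9S,11S,13R,14R,15R,16E,18E)-19-bromo-2-ethyl-3,5,9,11,13,15-hexahydroxy-14-methylnonadeca-16,18-dienoate | I/C=C/C=C/[C@@H](C)[C@@H](C)OC(=O)[C@@H](CC)[C@H](O)C[C@@H](O)CCC[C@H](O)C[C@H](O)C[C@@H](O)[C@@H](C)[C@H](O)/C=C/C=C/Br | intermediate
37 | (2R,3R,4E,6E,8E)-3-methyl-9-(tributylstannyl)nona-4,6,8-trien-2-yl (2S,3R,5S,9S,11S,13R,14R,15R,16E,18E)-19-bromo-2-ethyl-3,5,9,11,13,15-hexahydroxy-14-methylnonadeca-16,18-dienoate | CCCC[Sn](CCCC)(CCCC)/C=C/C=C/C=C/[C@@H](C)[C@@H](C)OC(=O)[C@@H](CC)[C@H](O)C[C@@H](O)CCC[C@H](O)C[C@H](O)C[C@@H](O)[C@@H](C)[C@H](O)/C=C/C=C/Br | intermediate (not isolated)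
38 | (3S,4R,6S,10S,12S,14R,15R,16R,17E,19E,21E,23E,25E,27R,28R)-3-ethyl-4,6,10,12,14,16-hexahydroxy-15,27,28-trimethyl-1-oxacyclooctacosa-17,19,21,23,25-pentaen-2-one (CNP0382847.1) | CC[C@@H]1C(=O)O[C@H](C)[C@H](C)/C=C/C=C/C=C/C=C/C=C/[C@@H](O)[C@H](C)[C@H](O)C[C@@H](O)C[C@@H](O)CCC[C@H](O)C[C@H]1O | target

## Step count and least certain steps

Total step count: 23. Longest linear sequence: 14 steps (steps 1–7, 12, 18–23).

Least certain steps:

1. Key step, step 23. What may go wrong: intermolecular coupling, in which one linchpin bridges two chains and leads to linear or cyclic oligomers; slow oxidative addition at the bromodiene, during which the trienylstannane is lost by protodestannylation or homocoupling; and photo-oxidative loss of the pentaene over a long reaction time. Fallback: the three-component event is divided into two two-component events. Setting out from 36, a Stille coupling with a large excess of 18 under mild conditions (PdCl2(MeCN)2, DMF, rt) caps only the iodide terminus and gives 37, which is isolated. 37 is then cyclised on its own under pseudo-high dilution with a copper-assisted catalyst system (Pd(PPh3)4, copper thiophene-2-carboxylate, DMF, rt). The ring closure is then a purely unimolecular step with no free linchpin present, and the sequence returns to the route at 38; no new compound is needed.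

2. Step 18. What may go wrong: poor facial selectivity at C13, because the Felkin preference of the α-methyl aldehyde opposes the 1,5-anti preference of the enolate, and epimerisation of 30 at C14 before it reacts. Fallback: control is moved from the enolate to the aldehyde by chelation. Setting out from 28, the C15 hydroxyl is protected as a PMB ether (PMB trichloroacetimidate, Sc(OTf)3 cat.) to give the C15 PMB ether amide F2, which i-Bu2AlH reduces to the aldehyde F3. In parallel, 22 is converted into its trimethylsilyl enol ether F4 (LiN(SiMe3)2, Me3SiCl, THF, −78 °C). A Mukaiyama aldol addition of F4 to F3 promoted by MgBr2·OEt2 passes through the six-membered chelate of the aldehyde, in which the C14 methyl and the C15 substituent shield the same face. Anti-Felkin, 1,3-anti attack, which is the configuration needed at C13, is therefore the reinforced outcome and gives the hydroxy ketone F5. F5 is carried through the operations of steps 19–22: Evans–Saksena reduction to the diol F6, silylation to the bis-TBS ether F7, DDQ removal of the three PMB groups to the triol F8, and HF·pyridine, which returns to the route at 36.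

3. Step 22. What may go wrong: attack of the liberated C5 hydroxyl on C1 with expulsion of the C27 alkoxide (δ-lactonisation with loss of the western arm), acyl migration, and incomplete cleavage of the hindered C13 silyl ether under conditions mild enough for the dienyl halides. Fallback: the ring is closed before the hydroxyls are freed. Setting out from 35, the stitching of step 23 with 18 is run on the silylated substrate and passes through the silylated trienylstannane F9 to give the macrocyclic tetrakis-TBS ether F10. In F10 the C27 alkoxide remains tethered, so translactonisation no longer fragments the molecule. HF·pyridine then removes the four silyl groups and returns to the route at 38.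

4. Step 21. What may go wrong: oxidation or cycloaddition of the quinone at the halodienes in competition with debenzylation, and partial loss of silyl ethers. Fallback: the hydride-abstraction mechanism is replaced by a non-oxidative, Lewis acid-assisted SN2 debenzylation. Setting out from 34, MgBr2·OEt2 and Me2S in CH2Cl2 cleave the two PMB ethers by attack of the sulfide at the benzylic carbon, with no oxidant and no oxocarbenium ion, and return to the route at 35; no new compound is needed.

5. Step 1. What may go wrong: dehydrogenation of the cyclic lactol form of the intermediate 5-hydroxypentanal to δ-valerolactone, which removes material before the second allylation; incomplete double addition; and a sense of induction opposite to the one assumed. Fallback: reagent control at the aldehyde oxidation level. Setting out from 1, Swern oxidation ((COCl)2, DMSO, Et3N, CH2Cl2, −78 °C) gives pentanedial F1, which is used at once in a double Brown allylation with commercial (+)-B-allyldiisopinocampheylborane (the reagent derived from (−)-α-pinene; Et2O, −78 °C; then NaOH, H2O2). This reagent is known to give the S configuration with unbranched aliphatic aldehydes, and the sequence returns to the route at 3.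

## Further compounds

F1 | step 1 | pentanedial (glutaraldehyde) | O=CCCCC=O
F2 | step 18 | (2S,3R,4E,6E)-7-bromo-N-methoxy-3-[(4-methoxybenzyl)oxy]-N,2-dimethylhepta-4,6-dienamide | CON(C)C(=O)[C@@H](C)[C@H](OCc1ccc(OC)cc1)/C=C/C=C/Br
F3 | step 18 | (2S,3R,4E,6E)-7-bromo-3-[(4-methoxybenzyl)oxy]-2-methylhepta-4,6-dienal | O=C[C@@H](C)[C@H](OCc1ccc(OC)cc1)/C=C/C=C/Br
F4 | step 18 | trimethylsilyl enol ether of 22 (terminal C11=C12) | I/C=C/C=C/[C@@H](C)[C@@H](C)OC(=O)[C@@H](CC)[C@H](O[Si](C)(C)C(C)(C)C)C[C@@H](OCc1ccc(OC)cc1)CCC[C@H](OCc1ccc(OC)cc1)CC(=C)O[Si](C)(C)C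
F5 | step 18 | analogue of 32 with a PMB ether in place of the TBS ether at C15 | I/C=C/C=C/[C@@H](C)[C@@H](C)OC(=O)[C@@H](CC)[C@H](O[Si](C)(C)C(C)(C)C)C[C@@H](OCc1ccc(OC)cc1)CCC[C@H](OCc1ccc(OC)cc1)CC(=O)C[C@@H](O)[C@@H](C)[C@H](OCc1ccc(OC)cc1)/C=C/C=C/Br
F6 | step 18 | analogue of 33 with a PMB ether at C15 (C11,C13-anti diol) | I/C=C/C=C/[C@@H](C)[C@@H](C)OC(=O)[C@@H](CC)[C@H](O[Si](C)(C)C(C)(C)C)C[C@@H](OCc1ccc(OC)cc1)CCC[C@H](OCc1ccc(OC)cc1)C[C@H](O)C[C@@H](O)[C@@H](C)[C@H](OCc1ccc(OC)cc1)/C=C/C=C/Br
F7 | step 18 | analogue of 34 with a PMB ether at C15 (TBS ethers at C3, C11 and C13) | I/C=C/C=C/[C@@H](C)[C@@H](C)OC(=O)[C@@H](CC)[C@H](O[Si](C)(C)C(C)(C)C)C[C@@H](OCc1ccc(OC)cc1)CCC[C@H](OCc1ccc(OC)cc1)C[C@H](O[Si](C)(C)C(C)(C)C)C[C@@H](O[Si](C)(C)C(C)(C)C)[C@@H](C)[C@H](OCc1ccc(OC)cc1)/C=C/C=C/Br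
F8 | step 18 | C5,C9,C15-triol with TBS ethers at C3, C11 and C13 | I/C=C/C=C/[C@@H](C)[C@@H](C)OC(=O)[C@@H](CC)[C@H](O[Si](C)(C)C(C)(C)C)C[C@@H](O)CCC[C@H](O)C[C@H](O[Si](C)(C)C(C)(C)C)C[C@@H](O[Si](C)(C)C(C)(C)C)[C@@H](C)[C@H](O)/C=C/C=C/Br
F9 | step 22 | tetrakis-TBS ether of 37 at C3, C11, C13 and C15 (not isolated) | CCCC[Sn](CCCC)(CCCC)/C=C/C=C/C=C/[C@@H](C)[C@@H](C)OC(=O)[C@@H](CC)[C@H](O[Si](C)(C)C(C)(C)C)C[C@@H](O)CCC[C@H](O)C[C@H](O[Si](C)(C)C(C)(C)C)C[C@@H](O[Si](C)(C)C(C)(C)C)[C@@H](C)[C@H](O[Si](C)(C)C(C)(C)C)/C=C/C=C/Br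
F10 | step 22 | tetrakis-TBS ether of 38 at the C3, C11, C13 and C15 hydroxyls (ring positions 4, 12, 14 and 16) | CC[C@@H]1C(=O)O[C@H](C)[C@H](C)/C=C/C=C/C=C/C=C/C=C/[C@@H](O[Si](C)(C)C(C)(C)C)[C@H](C)[C@H](O[Si](C)(C)C(C)(C)C)C[C@@H](O[Si](C)(C)C(C)(C)C)C[C@@H](O)CCC[C@H](O)C[C@H]1O[Si](C)(C)C(C)(C)C
F0 | step 23 | none | none
F0 | step 21 | none | none
A1 | alternative 1 | seco acid of 38 with free C27 hydroxyl and TBS ethers at C3, C5, C9, C11, C13 and C15 | C[C@@H](O)[C@H](C)/C=C/C=C/C=C/C=C/C=C/[C@@H](O[Si](C)(C)C(C)(C)C)[C@H](C)[C@H](O[Si](C)(C)C(C)(C)C)C[C@@H](O[Si](C)(C)C(C)(C)C)C[C@@H](O[Si](C)(C)C(C)(C)C)CCC[C@H](O[Si](C)(C)C(C)(C)C)C[C@@H](O[Si](C)(C)C(C)(C)C)[C@H](CC)C(=O)O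
A2 | alternative 2 | open-chain ester with a C21 diethyl phosphonate on the western diene and a C20 aldehyde on the eastern diene (hexakis-TBS ether) | CCOP(=O)(OCC)C/C=C/C=C/[C@@H](C)[C@@H](C)OC(=O)[C@@H](CC)[C@H](O[Si](C)(C)C(C)(C)C)C[C@@H](O[Si](C)(C)C(C)(C)C)CCC[C@H](O[Si](C)(C)C(C)(C)C)C[C@H](O[Si](C)(C)C(C)(C)C)C[C@@H](O[Si](C)(C)C(C)(C)C)[C@@H](C)[C@H](O[Si](C)(C)C(C)(C)C)/C=C/C=C/C=O
A3 | alternative 3 | open-chain ester with a C16 pentaenyl iodide and a C15 aldehyde (pentakis-TBS ether) | I/C=C/C=C/C=C/C=C/C=C/[C@@H](C)[C@@H](C)OC(=O)[C@@H](CC)[C@H](O[Si](C)(C)C(C)(C)C)C[C@@H](O[Si](C)(C)C(C)(C)C)CCC[C@H](O[Si](C)(C)C(C)(C)C)C[C@H](O[Si](C)(C)C(C)(C)C)C[C@@H](O[Si](C)(C)C(C)(C)C)[C@@H](C)C=O
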